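**Retrosynthetic overview**
1. Target 19 ⇐ BBr3 demethylation of tri-O-methyl triacid 18; its C3 carboxyl ⇐ periodate cleavage and Pinnick oxidation of a glyceraldehyde-derived dioxolane (15 → 17 → 18).
2. Isochromanone ring (formed second, kept to the end) ⇐ hydroxide-triggered lactone switch of cis-γ-butyrolactone acid 13: the opened carboxylate cannot re-lactonise, so the alkoxide closes on the aryl methyl ester.
3. Succinate CH2CO2H and the C2' centre ⇐ nitromethane Michael addition to α-methylene-γ-butyrolactone 11 (trans to aryl by equilibration), then nitro → CO2H.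
4. Key C3–C4 bond and the temporary γ-lactone ring (formed first) ⇐ zinc Barbier carbonyl allylation of (R)-glyceraldehyde acetonide 8 with γ-aryl 2-(ethoxycarbonyl)allyl bromide 6 (syn, Felkin–Anh), then lactonisation.
5. 6 ⇐ Wohl–Ziegler bromination and Wittig olefination from aldehyde 3 ⇐ Rieche formylation of methyl 3,4,5-trimethoxybenzoate 1; 8 ⇐ D-mannitol diacetonide 7.

Assumption: the SMILES is read literally, i.e. (2R)-2-[(3S,4S)-3-carboxy-5,6,7-trihydroxy-1-oxo-3,4-dihydro-1H-isochromen-4-yl]butanedioic acid (3,4-trans ring, side-chain centre R); C3, C4 and C2' below refer to this numbering.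

**Route**

Step 1
Reactants: 1 methyl 3,4,5-trimethoxybenzoate
Product: 3 methyl 2-formyl-3,4,5-trimethoxybenzoate, via α-chloro ether 2 (not isolated)
Conditions: Cl2CHOMe (2 equiv), TiCl4 (2.2 equiv), CH2Cl2, −10 °C to rt; then ice/1 M HCl
Reagents that add atoms: dichloromethyl methyl ether ClC(Cl)OC; water O
Why: Rieche formylation (electrophilic aromatic substitution) can only occur at the two equivalent free positions, which are ortho/para to methoxy groups, and aqueous hydrolysis of the α-chloro ether releases the aldehyde.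

Step 2
Reactants: 3 methyl 2-formyl-3,4,5-trimethoxybenzoate; 4 ethyl 2-(triphenylphosphoranylidene)propanoate
Product: 5 ethyl (2E)-3-[6-(methoxycarbonyl)-2,3,4-trimethoxyphenyl]-2-methylprop-2-enoate
Conditions: toluene, 110 °C, 16 h
Reagents that add atoms: none
Why: Wittig olefination with a stabilised ylide tolerates the hindered, ester-flanked aldehyde (no alkoxide persists that could close a phthalide) and gives the (E)-alkene with aryl trans to CO2Et.

Step 3
Reactants: 5 ethyl (2E)-3-[6-(methoxycarbonyl)-2,3,4-trimethoxyphenyl]-2-methylprop-2-enoate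
Product: 6 ethyl (2Z)-2-(bromomethyl)-3-[6-(methoxycarbonyl)-2,3,4-trimethoxyphenyl]prop-2-enoate
Conditions: NBS (1.1 equiv), AIBN (5 mol %), PhCF3, 85 °C
Reagents that add atoms: N-bromosuccinimide O=C1CCC(=O)N1Br
Why: Wohl–Ziegler radical allylic bromination attacks the only allylic C–H bonds, methyl ethers and the ester-deactivated ring survive non-polar radical conditions, and the alkene geometry is kept (the descriptor becomes Z by priority only).

Step 4
Reactants: 7 1,2:5,6-di-O-isopropylidene-D-mannitol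
Product: 8 (4R)-2,2-dimethyl-1,3-dioxolane-4-carbaldehyde
Conditions: NaIO4, sat. aq NaHCO3, CH2Cl2, rt; used fresh
Reagents that add atoms: none
Why: Malaprade glycol cleavage of the central diol gives two equivalents of the aldehyde with the chiral-pool (R) centre untouched.

Step 5
Reactants: 6 ethyl (2Z)-2-(bromomethyl)-3-[6-(methoxycarbonyl)-2,3,4-trimethoxyphenyl]prop-2-enoate; 8 (4R)-2,2-dimethyl-1,3-dioxolane-4-carbaldehyde
Product: 10 ethyl (3R,4S)-4-[(4R)-2,2-dimethyl-1,3-dioxolan-4-yl]-4-hydroxy-3-[6-(methoxycarbonyl)-2,3,4-trimethoxyphenyl]-2-methylidenebutanoate, via allylzinc bromide 9 (not isolated)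
Conditions: Zn dust (3 equiv), THF/sat. aq NH4Cl, 0 °C to rt; chromatography to remove minor diastereomers
Reagents that add atoms: none
Why: In this Barbier-type carbonyl allylation the allylzinc adds through its γ-carbon (SE2') via a chair transition state, so the fixed geometry of the reagent (aryl cis to CH2Zn) gives the syn hydroxyl/aryl relationship (C4), while Felkin–Anh attack anti to the dioxolane oxygen of 8 sets the carbinol centre (C3, S); aqueous conditions keep the esters intact.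

Step 6
Reactants: 10 ethyl (3R,4S)-4-[(4R)-2,2-dimethyl-1,3-dioxolan-4-yl]-4-hydroxy-3-[6-(methoxycarbonyl)-2,3,4-trimethoxyphenyl]-2-methylidenebutanoate
Product: 11 (4R,5S)-5-[(4R)-2,2-dimethyl-1,3-dioxolan-4-yl]-4-[6-(methoxycarbonyl)-2,3,4-trimethoxyphenyl]-3-methylideneoxolan-2-one
Conditions: PPTS (0.2 equiv), toluene, 60 °C, 4 Å MS
Reagents that add atoms: none
Why: Acid-catalysed 5-exo-trig lactonisation (intramolecular transesterification) onto the acrylate ester is much faster than six-ring attack on the deactivated, ortho-substituted methyl benzoate, and it touches no stereocentre, giving the 4,5-cis lactone.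

Step 7
Reactants: 11 (4R,5S)-5-[(4R)-2,2-dimethyl-1,3-dioxolan-4-yl]-4-[6-(methoxycarbonyl)-2,3,4-trimethoxyphenyl]-3-methylideneoxolan-2-one
Product: 12 (3R,4S,5S)-5-[(4R)-2,2-dimethyl-1,3-dioxolan-4-yl]-4-[6-(methoxycarbonyl)-2,3,4-trimethoxyphenyl]-3-(2-nitroethyl)oxolan-2-one
Conditions: MeNO2 (solvent), DBU (0.3 equiv), 0 °C to rt; then 40 °C to equilibrate
Reagents that add atoms: nitromethane C[N+](=O)[O-]
Why: Michael addition of the nitronate to the exocyclic enoate, followed by reversible protonation at the lactone α-carbon under DBU, places the nitroethyl chain trans to the neighbouring aryl group (the all-cis epimer is strongly disfavoured), which sets C2' as R.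

Step 8
Reactants: 12 (3R,4S,5S)-5-[(4R)-2,2-dimethyl-1,3-dioxolan-4-yl]-4-[6-(methoxycarbonyl)-2,3,4-trimethoxyphenyl]-3-(2-nitroethyl)oxolan-2-one
Product: 13 2-[(3R,4S,5S)-5-[(4R)-2,2-dimethyl-1,3-dioxolan-4-yl]-4-[6-(methoxycarbonyl)-2,3,4-trimethoxyphenyl]-2-oxooxolan-3-yl]acetic acid
Conditions: NaNO2 (3 equiv), AcOH (10 equiv), DMSO, 35 °C
Reagents that add atoms: sodium nitrite [Na+].[O-]N=O; water O
Why: This oxidative Nef-type conversion (nitrosation to the nitrolic acid, then hydroxamic acid, then carboxylic acid) turns the primary nitro group into CO2H under mildly acidic conditions that leave lactone, acetonide and all stereocentres alone.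

Step 9
Reactants: 13 2-[(3R,4S,5S)-5-[(4R)-2,2-dimethyl-1,3-dioxolan-4-yl]-4-[6-(methoxycarbonyl)-2,3,4-trimethoxyphenyl]-2-oxooxolan-3-yl]acetic acid
Product: 15 (2R)-2-[(3S,4S)-3-[(4R)-2,2-dimethyl-1,3-dioxolan-4-yl]-5,6,7-trimethoxy-1-oxo-3,4-dihydro-1H-isochromen-4-yl]butanedioic acid, via dilithium hydroxy-dicarboxylate 14 (not isolated)
Conditions: LiOH·H2O (2.05 equiv), THF/H2O, 0 °C; evaporate, azeotrope with toluene; KOtBu (1.2 equiv), THF/DMF, 0 °C to rt; cold 1 M HCl to pH 3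
Reagents that add atoms: lithium hydroxide [Li+].[OH-]
Why: Chemoselective saponification turns the γ-lactone carbonyl into an unreactive carboxylate, so the alkoxide generated next can only close by 6-exo-trig transesterification onto the aryl methyl ester (translactonisation); no C–O bond at a stereocentre is broken and carboxylate α-centres do not epimerise.

Step 10
Reactants: 15 (2R)-2-[(3S,4S)-3-[(4R)-2,2-dimethyl-1,3-dioxolan-4-yl]-5,6,7-trimethoxy-1-oxo-3,4-dihydro-1H-isochromen-4-yl]butanedioic acid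
Product: 17 (2R)-2-[(3S,4S)-3-formyl-5,6,7-trimethoxy-1-oxo-3,4-dihydro-1H-isochromen-4-yl]butanedioic acid, via diol 16 (not isolated)
Conditions: H5IO6 (2 equiv), EtOAc, rt
Reagents that add atoms: none
Why: Periodic acid hydrolyses the terminal acetonide and then performs Malaprade cleavage of the 1,2-diol to the aldehyde, and because the C3 oxygen is already acylated no lactone scrambling is possible.

Step 11
Reactants: 17 (2R)-2-[(3S,4S)-3-formyl-5,6,7-trimethoxy-1-oxo-3,4-dihydro-1H-isochromen-4-yl]butanedioic acid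
Product: 18 (2R)-2-[(3S,4S)-3-carboxy-5,6,7-trimethoxy-1-oxo-3,4-dihydro-1H-isochromen-4-yl]butanedioic acid
Conditions: NaClO2, NaH2PO4, 2-methyl-2-butene, t-BuOH/H2O, 0 °C to rt (run directly on crude 17)
Reagents that add atoms: sodium chlorite [Na+].[O-]Cl=O
Why: Pinnick oxidation converts the aldehyde to the acid at about pH 4 without epimerising C3, and the alkene scavenger protects the electron-rich ring from HOCl.

Step 12
Reactants: 18 (2R)-2-[(3S,4S)-3-carboxy-5,6,7-trimethoxy-1-oxo-3,4-dihydro-1H-isochromen-4-yl]butanedioic acid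
Product: 19 (2R)-2-[(3S,4S)-3-carboxy-5,6,7-trihydroxy-1-oxo-3,4-dihydro-1H-isochromen-4-yl]butanedioic acid
Conditions: BBr3 (10 equiv), CH2Cl2, −78 °C to rt; H2O, 0 °C; C18 chromatography (H2O/MeCN, 0.1 % HCO2H)
Reagents that add atoms: none
Why: BBr3 cleavage of the three aryl methyl ethers (Lewis-acid activation, then SN2 attack of bromide on methyl) is non-hydrolytic and cold, so the lactone, the acids and the three stereocentres are unchanged.

**Compound list**
1 | methyl 3,4,5-trimethoxybenzoate | COC(=O)c1cc(OC)c(OC)c(OC)c1 | starting material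
2 | methyl 2-[chloro(methoxy)methyl]-3,4,5-trimethoxybenzoate | COC(=O)c1cc(OC)c(OC)c(OC)c1C(Cl)OC | intermediate
3 | methyl 2-formyl-3,4,5-trimethoxybenzoate | COC(=O)c1cc(OC)c(OC)c(OC)c1C=O | intermediate
4 | ethyl 2-(triphenylphosphoranylidene)propanoate | CCOC(=O)C(C)=P(c1ccccc1)(c1ccccc1)c1ccccc1 | starting material
5 | ethyl (2E)-3-[6-(methoxycarbonyl)-2,3,4-trimethoxyphenyl]-2-methylprop-2-enoate | CCOC(=O)/C(C)=C/c1c(OC)c(OC)c(OC)cc1C(=O)OC | intermediate
6 | ethyl (2Z)-2-(bromomethyl)-3-[6-(methoxycarbonyl)-2,3,4-trimethoxyphenyl]prop-2-enoate | CCOC(=O)/C(CBr)=C/c1c(OC)c(OC)c(OC)cc1C(=O)OC | intermediate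
7 | 1,2:5,6-di-O-isopropylidene-D-mannitol, (1S,2S)-1,2-bis[(4R)-2,2-dimethyl-1,3-dioxolan-4-yl]ethane-1,2-diol | CC1(C)OC[C@@H](O1)[C@@H](O)[C@H](O)[C@H]1COC(C)(C)O1 | starting material
8 | (4R)-2,2-dimethyl-1,3-dioxolane-4-carbaldehyde, (R)-glyceraldehyde acetonide | O=C[C@H]1COC(C)(C)O1 | intermediate
9 | ethyl (2Z)-2-[(bromozincio)methyl]-3-[6-(methoxycarbonyl)-2,3,4-trimethoxyphenyl]prop-2-enoate (allylzinc bromide) | CCOC(=O)/C(C[Zn]Br)=C/c1c(OC)c(OC)c(OC)cc1C(=O)OC | intermediate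
10 | ethyl (3R,4S)-4-[(4R)-2,2-dimethyl-1,3-dioxolan-4-yl]-4-hydroxy-3-[6-(methoxycarbonyl)-2,3,4-trimethoxyphenyl]-2-methylidenebutanoate | C=C(C(=O)OCC)[C@@H](c1c(OC)c(OC)c(OC)cc1C(=O)OC)[C@H](O)[C@H]1COC(C)(C)O1 | intermediate
11 | (4R,5S)-5-[(4R)-2,2-dimethyl-1,3-dioxolan-4-yl]-4-[6-(methoxycarbonyl)-2,3,4-trimethoxyphenyl]-3-methylideneoxolan-2-one | O=C1O[C@H]([C@H]2COC(C)(C)O2)[C@H](c2c(OC)c(OC)c(OC)cc2C(=O)OC)C1=C | intermediate
12 | (3R,4S,5S)-5-[(4R)-2,2-dimethyl-1,3-dioxolan-4-yl]-4-[6-(methoxycarbonyl)-2,3,4-trimethoxyphenyl]-3-(2-nitroethyl)oxolan-2-one | O=C1O[C@H]([C@H]2COC(C)(C)O2)[C@H](c2c(OC)c(OC)c(OC)cc2C(=O)OC)[C@H]1CC[N+](=O)[O-] | intermediate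
13 | 2-[(3R,4S,5S)-5-[(4R)-2,2-dimethyl-1,3-dioxolan-4-yl]-4-[6-(methoxycarbonyl)-2,3,4-trimethoxyphenyl]-2-oxooxolan-3-yl]acetic acid | O=C1O[C@H]([C@H]2COC(C)(C)O2)[C@H](c2c(OC)c(OC)c(OC)cc2C(=O)OC)[C@H]1CC(=O)O | intermediate
14 | dilithium (2R)-2-[(1S,2S)-2-[(4R)-2,2-dimethyl-1,3-dioxolan-4-yl]-2-hydroxy-1-[6-(methoxycarbonyl)-2,3,4-trimethoxyphenyl]ethyl]butanedioate | [Li+].[Li+].[O-]C(=O)C[C@@H](C([O-])=O)[C@@H](c1c(OC)c(OC)c(OC)cc1C(=O)OC)[C@H](O)[C@H]1COC(C)(C)O1 | intermediate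
15 | (2R)-2-[(3S,4S)-3-[(4R)-2,2-dimethyl-1,3-dioxolan-4-yl]-5,6,7-trimethoxy-1-oxo-3,4-dihydro-1H-isochromen-4-yl]butanedioic acid | OC(=O)C[C@@H](C(=O)O)[C@H]1c2c(cc(OC)c(OC)c2OC)C(=O)O[C@@H]1[C@H]3COC(C)(C)O3 | intermediate
16 | (2R)-2-[(3S,4S)-3-[(1R)-1,2-dihydroxyethyl]-5,6,7-trimethoxy-1-oxo-3,4-dihydro-1H-isochromen-4-yl]butanedioic acid | OC(=O)C[C@@H](C(=O)O)[C@H]1c2c(cc(OC)c(OC)c2OC)C(=O)O[C@@H]1[C@H](O)CO | intermediate
17 | (2R)-2-[(3S,4S)-3-formyl-5,6,7-trimethoxy-1-oxo-3,4-dihydro-1H-isochromen-4-yl]butanedioic acid | OC(=O)C[C@@H](C(=O)O)[C@H]1c2c(cc(OC)c(OC)c2OC)C(=O)O[C@@H]1C=O | intermediate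
18 | (2R)-2-[(3S,4S)-3-carboxy-5,6,7-trimethoxy-1-oxo-3,4-dihydro-1H-isochromen-4-yl]butanedioic acid | OC(=O)C[C@@H](C(=O)O)[C@H]1c2c(cc(OC)c(OC)c2OC)C(=O)O[C@@H]1C(=O)O | intermediate
19 | (2R)-2-[(3S,4S)-3-carboxy-5,6,7-trihydroxy-1-oxo-3,4-dihydro-1H-isochromen-4-yl]butanedioic acid | O=C(O)C[C@@H](C(=O)O)[C@H]1c2c(cc(O)c(O)c2O)C(=O)O[C@@H]1C(=O)O | target

**Totals**
Total steps: 12. Longest linear sequence: 11 steps (1 → 3 → 5 → 6 → 10 → 11 → 12 → 13 → 15 → 17 → 18 → 19; step 4 is a one-step side branch to 8).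

**Three steps most likely to fail, with fallbacks**

Step 5 is the most exposed. The γ-carbon carries a 2,6-disubstituted aryl ring, so γ-attack may be slow, and the Felkin selectivity of an aqueous zinc reagent is only moderate. The fallback replaces the Barbier reaction by a closed-transition-state allylboration. It sets out from 6: CuCl-catalysed borylation (B2pin2, KOAc, DMF, rt) gives the allylboronate ethyl (2E)-3-[6-(methoxycarbonyl)-2,3,4-trimethoxyphenyl]-2-[(4,4,5,5-tetramethyl-1,3,2-dioxaborolan-2-yl)methyl]prop-2-enoate F1. F1 is heated with 8 (toluene, 80 °C, or Sc(OTf)3 10 mol % in CH2Cl2 at −78 °C), the same chair transition state gives the syn, Felkin adduct, and aqueous work-up of the borate brings the route back at 10.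

Step 9 can fail by competing saponification of the aryl ester or by incomplete ring closure, after which acidification simply regenerates γ-lactone 13. The fallback is a protecting-group-directed switch that sets out from 13, opened to 14 as in step 9.
- Silylation of the dried salt (TBSOTf, 2,6-lutidine, CH2Cl2) gives the tris-silyl compound bis(tert-butyldimethylsilyl) (2R)-2-[(1S,2S)-2-[(tert-butyldimethylsilyl)oxy]-2-[(4R)-2,2-dimethyl-1,3-dioxolan-4-yl]-1-[6-(methoxycarbonyl)-2,3,4-trimethoxyphenyl]ethyl]butanedioate F2.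
- K2CO3 in aqueous MeOH cleaves only the silyl esters and leaves (2R)-2-[(1S,2S)-2-[(tert-butyldimethylsilyl)oxy]-2-[(4R)-2,2-dimethyl-1,3-dioxolan-4-yl]-1-[6-(methoxycarbonyl)-2,3,4-trimethoxyphenyl]ethyl]butanedioic acid F3, which cannot lactonise.
- O-tert-butyl-N,N'-diisopropylisourea (CH2Cl2, rt to 40 °C) gives di-tert-butyl (2R)-2-[(1S,2S)-2-[(tert-butyldimethylsilyl)oxy]-2-[(4R)-2,2-dimethyl-1,3-dioxolan-4-yl]-1-[6-(methoxycarbonyl)-2,3,4-trimethoxyphenyl]ethyl]butanedioate F4.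
- TBAF (THF, rt) removes the silyl ether; the liberated alkoxide, offered only hindered tert-butyl esters as alternatives, closes onto the aryl methyl ester to give di-tert-butyl (2R)-2-[(3S,4S)-3-[(4R)-2,2-dimethyl-1,3-dioxolan-4-yl]-5,6,7-trimethoxy-1-oxo-3,4-dihydro-1H-isochromen-4-yl]butanedioate F5.
- TFA/H2O (9:1, rt) removes both tert-butyl esters and the acetonide, and the route is rejoined at diol 16, which is cleaved with H5IO6 or NaIO4 as in step 10 to give 17.

Step 3 can fail by bromination of the electron-rich ring at its last free position or by over-bromination. The fallback replaces radical bromination by oxidation and substitution. It sets out from 5: SeO2 (cat.) with t-BuOOH (dioxane, 80 °C) gives the allylic alcohol ethyl (2E)-2-(hydroxymethyl)-3-[6-(methoxycarbonyl)-2,3,4-trimethoxyphenyl]prop-2-enoate F6, and an Appel reaction (CBr4, PPh3, CH2Cl2, 0 °C) brings the route back at 6.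

**Further compounds**
F1 | step 5 | ethyl (2E)-3-[6-(methoxycarbonyl)-2,3,4-trimethoxyphenyl]-2-[(4,4,5,5-tetramethyl-1,3,2-dioxaborolan-2-yl)methyl]prop-2-enoate | CCOC(=O)/C(CB1OC(C)(C)C(C)(C)O1)=C/c1c(OC)c(OC)c(OC)cc1C(=O)OC
F2 | step 9 | bis(tert-butyldimethylsilyl) (2R)-2-[(1S,2S)-2-[(tert-butyldimethylsilyl)oxy]-2-[(4R)-2,2-dimethyl-1,3-dioxolan-4-yl]-1-[6-(methoxycarbonyl)-2,3,4-trimethoxyphenyl]ethyl]butanedioate | CC(C)(C)[Si](C)(C)OC(=O)C[C@@H](C(=O)O[Si](C)(C)C(C)(C)C)[C@@H](c1c(OC)c(OC)c(OC)cc1C(=O)OC)[C@H](O[Si](C)(C)C(C)(C)C)[C@H]1COC(C)(C)O1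
F3 | step 9 | (2R)-2-[(1S,2S)-2-[(tert-butyldimethylsilyl)oxy]-2-[(4R)-2,2-dimethyl-1,3-dioxolan-4-yl]-1-[6-(methoxycarbonyl)-2,3,4-trimethoxyphenyl]ethyl]butanedioic acid | OC(=O)C[C@@H](C(=O)O)[C@@H](c1c(OC)c(OC)c(OC)cc1C(=O)OC)[C@H](O[Si](C)(C)C(C)(C)C)[C@H]1COC(C)(C)O1
F4 | step 9 | di-tert-butyl (2R)-2-[(1S,2S)-2-[(tert-butyldimethylsilyl)oxy]-2-[(4R)-2,2-dimethyl-1,3-dioxolan-4-yl]-1-[6-(methoxycarbonyl)-2,3,4-trimethoxyphenyl]ethyl]butanedioate | CC(C)(C)OC(=O)C[C@@H](C(=O)OC(C)(C)C)[C@@H](c1c(OC)c(OC)c(OC)cc1C(=O)OC)[C@H](O[Si](C)(C)C(C)(C)C)[C@H]1COC(C)(C)O1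
F5 | step 9 | di-tert-butyl (2R)-2-[(3S,4S)-3-[(4R)-2,2-dimethyl-1,3-dioxolan-4-yl]-5,6,7-trimethoxy-1-oxo-3,4-dihydro-1H-isochromen-4-yl]butanedioate | CC(C)(C)OC(=O)C[C@@H](C(=O)OC(C)(C)C)[C@H]1c2c(cc(OC)c(OC)c2OC)C(=O)O[C@@H]1[C@H]3COC(C)(C)O3
F6 | step 3 | ethyl (2E)-2-(hydroxymethyl)-3-[6-(methoxycarbonyl)-2,3,4-trimethoxyphenyl]prop-2-enoate | CCOC(=O)/C(CO)=C/c1c(OC)c(OC)c(OC)cc1C(=O)OC
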